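The runs stem from a simulated flask with constants of no real substance; the scatter is artificial.

The length of a chain at the end is reckoned here by dividing the free monomer that has entered chains by the initiator lost, both as accumulated amounts at the same moment. Each initiator lost gives two radicals, and two radicals that join make one chain, so one chain is counted per initiator lost, with living chains set aside.

common to all: initiator 87 µM

| flask | free monomer | protic impurity | remark | time |
|---|---|---|---|---|
| Tuesday's | 0.040 M (fed, over 8.0 h) | 0.031 M | run made earlier; the fed solution adds 0.50 times the starting volume |  |
| Friday's | 0.080 M (fed, over 8.0 h) | 0.031 M | run made earlier; the fed solution adds 0.50 times the starting volume |  |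
| beta | 0.031 M (fed, over 8.0 h) | 0.0310 M | the fed solution adds 0.50 times the starting volume | 30 h |
| theta | 0.050 M (fed, over 8.0 h) | 0.0310 M | the fed solution adds 0.50 times the starting volume | 30 h |

- in percentages every species weighs as the free monomer in it: one self-condensation product counts as two
- charges are per starting volume, the dose included; the dosed solution carries all of it
- the average divides the monomer in chains by the number of chains, living and dead together; two radicals that join make one chain
- the earlier runs were read with a standard deviation of 1 percentage point
- what may be going on: free monomer + growing radical -> monomer in chains + growing radical; 2 free monomer -> self-condensation product; 2 growing radical -> dead chain; protic impurity + free monomer -> quenched substrate; initiator -> 2 initiating radical; free monomer + initiating radical -> growing radical + monomer in chains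
- the earlier runs do not show the number of chains; that part of a forecast is a guess
- percentages count the whole charge, also what has not yet gone in

1. which of the two ends with the longer chains by the average number of monomer units in a chain (living and dead chains, two that joined counted as one) ("neither" if they lie within 10%) (beta / theta / neither)
2. average number of monomer units in a chain (living and dead chains, two that joined counted as one) at the end, beta
3. average number of monomer units in a chain (living and dead chains, two that joined counted as one) at the end, theta

| run | time / h | monomer in chains / % | free monomer / % |
|---|---|---|---|
| Tuesday's | 1.00 | 0.6 | 12.5 |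
| Tuesday's | 3.00 | 2.3 | 34.6 |
| Tuesday's | 6.00 | 3.1 | 65.5 |
| Tuesday's | 10.0 | 5.8 | 78.7 |
| Tuesday's | 12.0 | 6.7 | 74.1 |
| Tuesday's | 15.0 | 11.2 | 66.8 |
| Tuesday's | 20.0 | 12.6 | 58.4 |
| Friday's | 1.50 | 0 | 17.0 |
| Friday's | 2.50 | 0.8 | 30.3 |
| Friday's | 4.00 | 1.3 | 43.9 |
| Friday's | 6.00 | 4.3 | 64.6 |
| Friday's | 10.0 | 4.8 | 80.8 |
| Friday's | 15.0 | 8.2 | 69.2 |
| Friday's | 20.0 | 12.9 | 62.2 |

(each reading ± 1 percentage point)

At 20.0 h, Tuesday's run holds 12.6% in chains and Friday's 12.9%, although Friday's charge is twice Tuesday's. Uptake therefore reads as pseudo-first-order in free monomer, and at this initiator charge the share in chains does not follow the charge. The two runs average 12.8%, after a gain of 7.5 percentage points over the preceding 10.0 h. Free monomer shrank by a factor 0.756 over that stretch, so the next stretch, to 30 h, adds 5.6 points. The share then reaches 18.4%, taken for beta and theta alike.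

Call the chain yield the share of free monomer in chains divided by the share of initiator lost. Length is then chain yield times the ratio of the two charges, both per starting volume, so the feed's dilution cancels. No reading shows the initiator. Guessing half lost gives a yield of 0.368, so beta reaches 131 and theta 211.

That guess is the weak link, but it cancels in the comparison. Theta over beta is 1.61, outside the margin, whatever share is lost.

The forecast says theta, with 85 for beta and 140 for theta: “The chain count is a guess.” It counts about 65 µM chains per starting volume, where the reckoning here has 43.5 µM.

The flask gives theta, with 106 for beta and 175 for theta.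

    free monomer + growing radical → monomer in chains + growing radical, rate k1*[growing radical]*[free monomer] (k = 1060 M⁻¹ s⁻¹)
    2 free monomer → self-condensation product (k = 1.31 × 10⁻⁶ M⁻¹ s⁻¹)
    2 growing radical → dead chain (k = 4.50 × 10⁷ M⁻¹ s⁻¹)
    protic impurity + free monomer → quenched substrate (k = 4.19 × 10⁻⁴ M⁻¹ s⁻¹)
    initiator → 2 initiating radical (k = 7.68 × 10⁻⁶ s⁻¹)
    free monomer + initiating radical → growing radical + monomer in chains (k = 2.15 × 10⁵ M⁻¹ s⁻¹)

Theta holds 17.2% in chains and has lost 56.4% of its initiator, a chain yield of 0.304 against the 0.368 reckoned. Dead chains stand at 3.27 × 10⁻⁵ M, or 49.0 µM per starting volume, beside 49.0 µM of initiator lost. The neighbour of theta is charged with 5.2 × 10⁻⁵ M of initiator. Scaling the yield by the square root of the initiator ratio gives 0.235, hence a length of 226. That flask holds 13.6% in chains and ends at 232.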